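In drimane numbering, ring A is cut at C3–C4. Ring B (C5 to C10, oxygen at C8, the gem-dimethyl carbon C4 hanging on C5, methyl on C10, C11 on C9) is the six-membered ring of a pinane whose cyclobutane bond C4–C7 has been opened. The key step does this opening with a Lewis acid on a verbenone-derived nopinone: the C8 enolate and a tertiary C4 cation form, and a (Z)-vinylsilane on the C1 chain captures the cation through C3, closing ring A as the trans-fused Δ2 olefin. The precursor is 4-methyl-4-[(Z)-3-(trimethylsilyl)allyl]-3-(silyloxymethyl)nopinone with both new groups on the face opposite the gem-dimethyl bridge.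

Key step: step 8

Remark: drimane numbering is used for decalins and pinane numbering (C2 carbonyl, C4 quaternary, C6 gem-dimethyl bridge, C7 methylene bridge) for bicyclic compounds; the C11 oxygen is carried as a tert-butyldiphenylsilyl ether (stable to TiCl4 and hot AcOH) and the hydroxymethyl group is added only after the alkyne chain is complete, so that no base meets a β-silyloxy ketone; (1S,5S)-verbenone maps onto the (2R,5S,9S,10R) target, with C11 trans and the C2 acetate cis to the C10 methyl.

Step 1
Reactants: 1 (1S,5S)-(−)-verbenone; 2 allyltrimethylsilane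
Product: 4 4-allyl-4-methylnopinone (allyl anti to the gem-dimethyl bridge), via trichlorotitanium enolate 3 (not isolated)
Conditions: TiCl4 (added last), CH2Cl2, −78 °C; then H2O
Reagents that add atoms: none
Why: Hosomi–Sakurai conjugate allylation of the TiCl4-activated enone, in which the inner methyl of the C6 bridge shields one face so that allyl enters C4 from the methylene-bridge side and fixes the quaternary centre that becomes C10; the adduct rests as a titanium enolate, which is not prone to cyclobutane cleavage before the quench.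

Step 2
Reactants: 4 4-allyl-4-methylnopinone
Product: 6 4-methyl-4-(2-oxoethyl)nopinone, via ozonide 5 (not isolated)
Conditions: O3, CH2Cl2, −78 °C; then PPh3, −78 °C → rt
Reagents that add atoms: ozone, [O-][O+]=O
Why: Ozonolysis with reductive work-up cleaves the only C=C bond to the aldehyde, while the ketone and cyclobutane are inert and no stereocentre is touched.

Step 3
Reactants: 6 4-methyl-4-(2-oxoethyl)nopinone
Product: 7 4-methyl-4-(prop-2-ynyl)nopinone
Conditions: dimethyl (1-diazo-2-oxopropyl)phosphonate, K2CO3, MeOH, 0 °C → rt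
Reagents that add atoms: dimethyl (1-diazo-2-oxopropyl)phosphonate, CC(=O)C(=[N+]=[N-])P(=O)(OC)OC
Why: Seyferth–Gilbert homologation in the Ohira–Bestmann variant converts the aldehyde into the terminal alkyne under carbonate conditions, which the ketone tolerates because its only enolisable position (C3) is still a plain methylene.

Step 4
Reactants: 7 4-methyl-4-(prop-2-ynyl)nopinone
Product: 9 trimethylsilyl enol ether (C2=C3) of 4-methyl-4-[3-(trimethylsilyl)prop-2-ynyl]nopinone, via dilithium enolate acetylide 8 (not isolated)
Conditions: LiN(iPr)2 (2.3 equiv), THF, −78 °C; Me3SiCl (2.6 equiv), −78 → 0 °C; cold aq NaHCO3 work-up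
Reagents that add atoms: chlorotrimethylsilane, C[Si](C)(C)Cl
Why: Double deprotonation gives the C3 enolate (the bridgehead C1 cannot enolise) together with the acetylide, and Me3SiCl then effects enolate O-silylation and acetylide C-silylation in one pot, the enolate shielding the ketone from the acetylide.

Step 5
Reactants: 9 trimethylsilyl enol ether of 4-methyl-4-[3-(trimethylsilyl)prop-2-ynyl]nopinone
Product: 10 3-(hydroxymethyl)-4-methyl-4-[3-(trimethylsilyl)prop-2-ynyl]nopinone (CH2OH anti to the gem-dimethyl bridge)
Conditions: aq HCHO (37%), Yb(OTf)3 (10 mol %), THF, rt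
Reagents that add atoms: formaldehyde, C=O
Why: Lanthanide-triflate-catalysed aqueous Mukaiyama aldol (hydroxymethylation) of the silyl enol ether, in which formaldehyde bonds to C3 on the face away from the gem-dimethyl bridge, placing CH2OH cis to the propargyl chain and trans to the C4 methyl (the future C9 configuration); the alkynylsilane is stable to these conditions.

Step 6
Reactants: 10 3-(hydroxymethyl)-4-methyl-4-[3-(trimethylsilyl)prop-2-ynyl]nopinone
Product: 11 3-[(tert-butyldiphenylsilyloxy)methyl]-4-methyl-4-[3-(trimethylsilyl)prop-2-ynyl]nopinone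
Conditions: tBuPh2SiCl, imidazole, CH2Cl2, rt
Reagents that add atoms: tert-butyl(chloro)diphenylsilane, CC(C)(C)[Si](Cl)(c1ccccc1)c1ccccc1
Why: Imidazole-mediated O-silylation of the primary alcohol, mild enough to leave the C3 stereocentre alone and giving an ether bulky and robust enough for TiCl4 and hot acetic acid.

Step 7
Reactants: 11 3-[(tert-butyldiphenylsilyloxy)methyl]-4-methyl-4-[3-(trimethylsilyl)prop-2-ynyl]nopinone
Product: 12 3-[(tert-butyldiphenylsilyloxy)methyl]-4-methyl-4-[(Z)-3-(trimethylsilyl)allyl]nopinone
Conditions: H2 (1 atm), Pd/CaCO3 poisoned with Pb(OAc)2, quinoline, EtOAc, rt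
Reagents that add atoms: none
Why: Syn semi-hydrogenation of the silylalkyne on lead-poisoned palladium should deliver the (Z)-vinylsilane stereospecifically, the geometry needed for ring-forming ipso substitution, with ketone and silyl ether inert.

Step 8
Reactants: 12 3-[(tert-butyldiphenylsilyloxy)methyl]-4-methyl-4-[(Z)-3-(trimethylsilyl)allyl]nopinone
Product: 15 trans-fused 4,4,10-trimethyl-Δ2-octalin-8-one with axial CH2OSi(tBu)Ph2 on C9, via ring-opened titanium enolate cation 13 (not isolated), via cyclised trichlorotitanium enolate 14 (not isolated)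
Conditions: TiCl4 (2.2 equiv), CH2Cl2, −78 → −30 °C; aq NaHCO3 quench at −78 °C
Reagents that add atoms: none
Why: Proposed new method: TiCl4 binds the ketone oxygen (pinane C2, future C8) and the strained cyclobutane bond from the α-carbon to the gem-dimethyl carbon (pinane C1–C6, future C7–C4), held nearly parallel to the carbonyl π system, heterolyses to a chlorotitanium enolate and a tertiary cation at C4; the silicon-bearing carbon C3 of the (Z)-vinylsilane attacks this cation and the β-silyl cation at C2 loses Me3SiCl to leave the Δ2 olefin. The closest known reactions are the Lewis-acid opening of 4-arylnopinones in which a tethered phenol oxygen captures the tertiary cation to form a trans-fused pyran, and vinylsilane-terminated cation–olefin cyclisations; here a carbon π-nucleophile takes the place of the heteroatom. Ring A closes in the 6-endo-trig mode by ipso attack, and because the C1 chain on C10 and C4 on C5 are trans on ring B they can bridge only diequatorially, so the trans-decalin is the sole possible fusion. No stereocentre is created: C5, C9 and C10 come from the pinane template, and the enolate forms regiospecifically towards C7, so C9 is not exposed to enolisation before the quench. The step needs C–C capture to outrun proton loss to an isopropenyl group, chloride capture, protodesilylation and Prins-type attack of the vinylsilane on the complexed carbonyl. This should be secured by the chain sitting on the neighbouring carbon, by the β-silicon effect (only the (Z) isomer can place the C–Si bond pseudo-axial, parallel to the empty orbital at C2), and by the reversibility of chloride capture and proton loss under TiCl4/HCl.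

Step 9
Reactants: 15 trans-fused 4,4,10-trimethyl-Δ2-octalin-8-one with axial CH2OSi(tBu)Ph2 on C9
Product: 16 2,3-epoxide of 15 with oxygen on the H-5 face (anti to the C10 methyl)
Conditions: dimethyldioxirane, acetone/CH2Cl2, 0 °C
Reagents that add atoms: dimethyldioxirane, CC1(C)OO1
Why: Neutral dioxirane epoxidation (no Baeyer–Villiger reaction at C8, no acid or base at C9) should deliver oxygen to the Δ2 face opposite the axial methyls on C4 and C10, which sets C2 and C3 of the epoxide.

Step 10
Reactants: 16 2,3-epoxide of 15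
Product: 17 2-acetoxy-3-hydroxy-8-ketone (axial OAc at C2 cis to the C10 methyl; axial OH at C3 trans to it)
Conditions: AcOH, NaOAc, 70 °C
Reagents that add atoms: acetic acid, CC(=O)O
Why: Acetolysis of the epoxide under the Fürst–Plattner rule, where attack at C2 from the methyl-bearing face is the only trans-diaxial mode and avoids the neopentyl C3, setting the C2 acetate cis to the C10 methyl with inversion; the equatorial C9–H is poorly aligned for enolisation, so C9 should hold.

Step 11
Reactants: 17 2-acetoxy-3-hydroxy-8-ketone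
Product: 18 2-acetoxy-11-(tert-butyldiphenylsilyloxy)drim-8(12)-en-3-ol
Conditions: Zn, CH2Br2, TiCl4, THF (pre-formed reagent); then 17, CH2Cl2, 0 °C → rt
Reagents that add atoms: dibromomethane, BrCBr
Why: Takai–Lombardo methylenation is non-basic, so the C9 centre next to the ketone should not epimerise, and it tolerates the acetate and the free hydroxyl (excess reagent).

Step 12
Reactants: 18 2-acetoxy-11-(tert-butyldiphenylsilyloxy)drim-8(12)-en-3-ol
Product: 19 2-acetoxydrim-8(12)-ene-3,11-diol
Conditions: Bu4NF, AcOH (1:1), THF, 0 °C → rt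
Reagents that add atoms: none
Why: Buffered fluoride desilylation of the primary silyl ether, in which the trans-diaxial arrangement of acetate and C3 hydroxyl rules out acyl migration.

Step 13
Reactants: 19 2-acetoxydrim-8(12)-ene-3,11-diol; 20 isofraxidin (7-hydroxy-6,8-dimethoxycoumarin)
Product: 21 7-O-(2-acetoxy-3-hydroxydrim-8(12)-en-11-yl) ether of isofraxidin
Conditions: PPh3, DIAD, THF, 0 °C → rt
Reagents that add atoms: none
Why: Mitsunobu etherification of the primary alcohol with the acidic coumarin phenol; the axial neopentyl-type C3 hydroxyl should not compete and no stereocentre is involved.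

Step 14
Reactants: 21 7-O-(2-acetoxy-3-hydroxydrim-8(12)-en-11-yl) ether of isofraxidin
Product: 22 CNP0183157.1
Conditions: Dess–Martin periodinane, pyridine, CH2Cl2, 0 °C → rt
Reagents that add atoms: none
Why: Dess–Martin oxidation of the axial C3 alcohol under buffered conditions forms the ketone last, so the axial C2 acetate (the less stable epimer, cis to the C10 methyl) never meets epimerising conditions.

Compound list
1 | (1S,5S)-(−)-verbenone | CC1=CC(=O)[C@H]2C[C@@H]1C2(C)C | starting material
2 | allyltrimethylsilane | C=CC[Si](C)(C)C | starting material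
3 | trichlorotitanium enolate of 4 (Ti–O on C2, C2=C3) | C=CC[C@@]1(C)C=C(O[Ti](Cl)(Cl)Cl)[C@H]2C[C@@H]1C2(C)C | intermediate
4 | 4-allyl-4-methylnopinone (4-allyl-4,6,6-trimethylbicyclo[3.1.1]heptan-2-one; allyl anti, C4 methyl syn to the gem-dimethyl bridge) | C=CC[C@@]1(C)CC(=O)[C@H]2C[C@@H]1C2(C)C | intermediate
5 | ozonide (1,2,4-trioxolane) of 4 | C1OC(C[C@@]2(C)CC(=O)[C@H]3C[C@@H]2C3(C)C)OO1 | intermediate
6 | 4-methyl-4-(2-oxoethyl)nopinone | O=CC[C@@]1(C)CC(=O)[C@H]2C[C@@H]1C2(C)C | intermediate
7 | 4-methyl-4-(prop-2-ynyl)nopinone | C#CC[C@@]1(C)CC(=O)[C@H]2C[C@@H]1C2(C)C | intermediate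
8 | dilithium salt of 7 (C2 enolate, lithium acetylide) | [Li]C#CC[C@@]1(C)C=C(O[Li])[C@H]2C[C@@H]1C2(C)C | intermediate
9 | trimethylsilyl enol ether (C2=C3) of 4-methyl-4-[3-(trimethylsilyl)prop-2-ynyl]nopinone | C[Si](C)(C)C#CC[C@@]1(C)C=C(O[Si](C)(C)C)[C@H]2C[C@@H]1C2(C)C | intermediate
10 | 3-(hydroxymethyl)-4-methyl-4-[3-(trimethylsilyl)prop-2-ynyl]nopinone (CH2OH anti to the bridge, cis to the propargyl chain, trans to the C4 methyl) | C[Si](C)(C)C#CC[C@@]1(C)[C@@H](CO)C(=O)[C@H]2C[C@@H]1C2(C)C | intermediate
11 | 3-[(tert-butyldiphenylsilyloxy)methyl]-4-methyl-4-[3-(trimethylsilyl)prop-2-ynyl]nopinone | C[Si](C)(C)C#CC[C@@]1(C)[C@@H](CO[Si](c2ccccc2)(c2ccccc2)C(C)(C)C)C(=O)[C@H]2C[C@@H]1C2(C)C | intermediate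
12 | 3-[(tert-butyldiphenylsilyloxy)methyl]-4-methyl-4-[(Z)-3-(trimethylsilyl)allyl]nopinone | C[Si](C)(C)/C=C\C[C@@]1(C)[C@@H](CO[Si](c2ccccc2)(c2ccccc2)C(C)(C)C)C(=O)[C@H]2C[C@@H]1C2(C)C | intermediate
13 | ring-opened zwitterion: tetrachlorotitanate enolate (C7=C8) with the 2-propyl cation (C4) on C5 | C[Si](C)(C)/C=C\C[C@@]1(C)[C@@H](CO[Si](c2ccccc2)(c2ccccc2)C(C)(C)C)C(O[Ti-](Cl)(Cl)(Cl)Cl)=CC[C@@H]1[C+](C)C | intermediate
14 | trichlorotitanium enolate (C7=C8) of 15 | Cl[Ti](Cl)(Cl)OC1=CC[C@@H]2C(C)(C)C=CC[C@@]2(C)[C@H]1CO[Si](c3ccccc3)(c3ccccc3)C(C)(C)C | intermediate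
15 | trans-fused 4,4,10-trimethyl-Δ2-octalin-8-one with axial CH2OSi(tBu)Ph2 on C9 (trans to the C10 methyl, cis to H-5) | O=C1CC[C@@H]2C(C)(C)C=CC[C@@]2(C)[C@H]1CO[Si](c3ccccc3)(c3ccccc3)C(C)(C)C | intermediate
16 | 2,3-epoxide of 15, oxygen on the H-5 face | O=C1CC[C@@H]2C(C)(C)[C@H]3O[C@H]3C[C@@]2(C)[C@H]1CO[Si](c4ccccc4)(c4ccccc4)C(C)(C)C | intermediate
17 | 2-acetoxy-3-hydroxy-8-ketone (axial OAc at C2 cis to the C10 methyl, axial OH at C3 trans to it) | O=C1CC[C@@H]2C(C)(C)[C@@H](O)[C@H](OC(C)=O)C[C@@]2(C)[C@H]1CO[Si](c3ccccc3)(c3ccccc3)C(C)(C)C | intermediate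
18 | 2-acetoxy-11-(tert-butyldiphenylsilyloxy)drim-8(12)-en-3-ol | C=C1CC[C@@H]2C(C)(C)[C@@H](O)[C@H](OC(C)=O)C[C@@]2(C)[C@H]1CO[Si](c3ccccc3)(c3ccccc3)C(C)(C)C | intermediate
19 | 2-acetoxydrim-8(12)-ene-3,11-diol | C=C1CC[C@@H]2C(C)(C)[C@@H](O)[C@H](OC(C)=O)C[C@@]2(C)[C@H]1CO | intermediate
20 | isofraxidin (7-hydroxy-6,8-dimethoxycoumarin) | COc1cc2ccc(=O)oc2c(OC)c1O | starting material
21 | 7-O-(2-acetoxy-3-hydroxydrim-8(12)-en-11-yl) ether of isofraxidin | C=C1CC[C@@H]2C(C)(C)[C@@H](O)[C@H](OC(C)=O)C[C@@]2(C)[C@H]1COc1c(OC)cc2ccc(=O)oc2c1OC | intermediate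
22 | CNP0183157.1, the (2R,5S,9S,10R)-2-acetoxy-3-oxodrim-8(12)-en-11-yl ether of isofraxidin | C=C1CC[C@@H]2C(C)(C)C(=O)[C@H](OC(C)=O)C[C@@]2(C)[C@H]1COc1c(OC)cc2ccc(=O)oc2c1OC | target

Total step count: 14. Longest linear sequence: 14 steps (1 to 22); 2 and 20 are bought and enter in steps 1 and 13.

Steps most likely to fail

Step 8. The cation may be lost by proton elimination to an isopropenyl group or by chloride capture before ring closure, the vinylsilane may be protodesilylated by adventitious HCl, or the vinylsilane may add to the complexed carbonyl instead. The fallback separates the two events with known reactions and sets out from 12. The acetolytic cyclobutane opening established for nopinone-type ketones (BF3·OEt2, Zn(OAc)2, Ac2O, 0 °C) should give the ring-opened enol acetate bearing a 2-acetoxyprop-2-yl group on C5 F1. Ionisation of the tertiary acetate with SnCl4 in CH2Cl2 at −78 °C is then an ordinary vinylsilane-terminated cation–olefin cyclisation and should give the enol acetate of the decalone F2. Brief treatment with K2CO3 in MeOH at 0 °C cleaves the enol acetate and comes back to the route at 15.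

Step 10. The axial approach to C2 runs between the two axial methyls, so the opening may be slow and may give way to cationic rearrangement of ring A, or to elimination or epimerisation at C9 on long heating. The fallback uses water as a much smaller nucleophile and sets out from 16. Acid-catalysed hydrolysis (cat. HClO4, THF/H2O, 0 °C) should give the trans-diaxial 2,3-diol F3. The less hindered C3 hydroxyl is silylated selectively (Et3SiCl, imidazole, CH2Cl2, 0 °C) to the 3-O-triethylsilyl ether F4. The remaining axial C2 hydroxyl is acetylated under forcing conditions (Ac2O, DMAP, pyridine, 40 °C) to the 2-acetate 3-triethylsilyl ether F5. PPTS in MeOH at 0 °C removes only the triethylsilyl group and comes back to the route at 17.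

Step 13. Both partners are hindered (a phenol flanked by two methoxy groups and a β-branched axial primary alcohol), so the alkoxyphosphonium may form slowly or be intercepted by the hydrazinedicarboxylate instead of the phenol. The fallback replaces redox condensation by a Williamson etherification and sets out from 19. Selective triflation of the primary hydroxyl (Tf2O, 2,6-lutidine, CH2Cl2, −78 °C) should give the C11 triflate F6. Displacement with the cesium phenoxide of 20 (Cs2CO3, DMF, 0 °C → rt) comes back to the route at 21.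

Further compounds
F1 | step 8 | ring-opened enol acetate (C7=C8) with 2-acetoxyprop-2-yl on C5 | C[Si](C)(C)/C=C\C[C@@]1(C)[C@@H](CO[Si](c2ccccc2)(c2ccccc2)C(C)(C)C)C(OC(C)=O)=CC[C@@H]1C(C)(C)OC(C)=O
F2 | step 8 | enol acetate (C7=C8) of 15 | CC(=O)OC1=CC[C@@H]2C(C)(C)C=CC[C@@]2(C)[C@H]1CO[Si](c3ccccc3)(c3ccccc3)C(C)(C)C
F3 | step 10 | trans-diaxial 2,3-diol of the 8-ketone | O=C1CC[C@@H]2C(C)(C)[C@@H](O)[C@H](O)C[C@@]2(C)[C@H]1CO[Si](c3ccccc3)(c3ccccc3)C(C)(C)C
F4 | step 10 | 3-O-triethylsilyl ether of F3 | O=C1CC[C@@H]2C(C)(C)[C@@H](O[Si](CC)(CC)CC)[C@H](O)C[C@@]2(C)[C@H]1CO[Si](c3ccccc3)(c3ccccc3)C(C)(C)C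
F5 | step 10 | 2-acetate 3-O-triethylsilyl ether | O=C1CC[C@@H]2C(C)(C)[C@@H](O[Si](CC)(CC)CC)[C@H](OC(C)=O)C[C@@]2(C)[C@H]1CO[Si](c3ccccc3)(c3ccccc3)C(C)(C)C
F6 | step 13 | C11 triflate of 19 | C=C1CC[C@@H]2C(C)(C)[C@@H](O)[C@H](OC(C)=O)C[C@@]2(C)[C@H]1COS(=O)(=O)C(F)(F)F
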